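**Retrosynthetic overview**
- Target ⇐ C9 angeloylation, OH‑directed C9 ketone reduction and C8 isovaleroylation of a tricyclic 7,8‑diol‑1,9‑dione.
- Cyclobutane (last ring) ⇐ semipinacol 1,2‑shift: a transannular aldolate of bicyclo[2.2.1] type (C1 alkoxide, C11 mesylate) contracts to the bicyclo[3.1.1] core.
- Seven‑membered ring ⇐ one‑carbon ring expansion (β‑oxido carbenoid 1,2‑shift) of a cis‑fused 6/6 ketone; it also delivers the regiodefined C9/C10 enolate as its silyl ether.
- Second six‑membered ring ⇐ Mukaiyama–Michael/Michael annulation of a 2‑silyloxydiene onto an enantiopure cis‑5,6‑dioxygenated 4,4‑dimethylcyclohexenone.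
- First ring ⇐ proline aldol of hydroxyacetone with 2,2‑dimethylpropanedial (sets absolute configuration), then aldol cyclodehydration. Ring order: 6 → 6/6 → 6/7 → 6/7/4.

Assumption: locants in names follow a longipinane numbering defined here (C1 ring ketone, C2, C3(Me), C4, C5, C6 = CMe2, C7, C8, C9, C10 = C–Me, C11); the SMILES strings are definitive for configuration.

**Step 1**
Reactants: 1 2,2-dimethylpropane-1,3-diol
Product: 2 2,2-dimethylpropanedial
Conditions: (COCl)2, DMSO, CH2Cl2, −78 °C; Et3N, −78 → 0 °C; used as a dried solution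
Reagents that add atoms: none
Why: Swern oxidation of a 1,3-diol whose C2 is quaternary, so neither enolisation nor elimination can interfere; no stereocentre.

**Step 2**
Reactants: 2 2,2-dimethylpropanedial, 3 hydroxyacetone
Product: 4 (3S,4S)-3,4-dihydroxy-2,2-dimethyl-5-oxohexanal (anti-diol; in equilibrium with its five-membered lactol)
Conditions: (S)-proline (30 mol%), DMSO, rt; hydroxyacetone added slowly by syringe pump
Reagents that add atoms: none
Why: Proline-catalysed direct aldol addition of hydroxyacetone (enamine at the hydroxylated carbon) to an α-quaternary, non-enolisable aldehyde gives the anti-1,2-diol, and (S)-proline sets both carbinol centres (S,S), the source of absolute configuration; slow addition keeps the dialdehyde in excess over the donor and the mono-adduct masks its remaining formyl group as the lactol, so a second aldol is suppressed.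

**Step 3**
Reactants: 4 (3S,4S)-3,4-dihydroxy-2,2-dimethyl-5-oxohexanal
Product: 5 2-[(4S,5S)-5-acetyl-2,2-dimethyl-1,3-dioxolan-4-yl]-2-methylpropanal
Conditions: 2-methoxypropene, PPTS (cat.), CH2Cl2, 0 °C → rt
Reagents that add atoms: 2-methoxypropene, COC(C)=C
Why: Acetonide formation by trans-ketalisation traps the open diol form (cis-4,5-disubstituted dioxolane) without acetalising the aldehyde; stereocentres untouched.

**Step 4**
Reactants: 5 2-[(4S,5S)-5-acetyl-2,2-dimethyl-1,3-dioxolan-4-yl]-2-methylpropanal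
Product: 6 (3aS,7aS)-2,2,7,7-tetramethyl-7,7a-dihydro-1,3-benzodioxol-4(3aH)-one (= (5S,6S)-5,6-O-isopropylidene-5,6-dihydroxy-4,4-dimethylcyclohex-2-enone)
Conditions: Bn2NH·TFA, toluene, 50 °C
Reagents that add atoms: none
Why: Intramolecular aldol condensation (6-enolexo) of the methyl ketone onto the non-enolisable neopentyl aldehyde, pre-organised by the cis-dioxolane; no new stereocentre.

**Step 5**
Reactants: 7 (E)-pent-3-en-2-one
Product: 8 (E)-2-(tert-butyldimethylsilyloxy)penta-1,3-diene
Conditions: TBSOTf, Et3N, CH2Cl2, 0 °C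
Reagents that add atoms: tert-butyldimethylsilyl triflate, CC(C)(C)[Si](C)(C)OS(=O)(=O)C(F)(F)F
Why: Soft enolisation/O-silylation at the methyl group gives the cross-conjugated 2-silyloxydiene.

**Step 6**
Reactants: 6 enone acetonide, 8 (E)-2-(tert-butyldimethylsilyloxy)penta-1,3-diene
Product: 9 cis-fused 2,3-O-isopropylidene-2,3-dihydroxy-6-(tert-butyldimethylsilyloxy)-4,4,8-trimethyl-3,4,4a,5,8,8a-hexahydronaphthalen-1(2H)-one (decalin numbering; H-4a and H-8a cis to each other and to the acetonide oxygens)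
Conditions: Tf2NH (10 mol%), CH2Cl2, −78 → −40 °C; Et3N quench
Reagents that add atoms: none
Why: Triflimide-catalysed Mukaiyama–Michael/Michael annulation (stepwise formal [4+2], the variant used for hindered partners): the diene CH2 adds axially to C-β anti to the dioxolane oxygens and the enol silane then closes cis, giving the cis-fused ring with the TBS enol ether retained; the C8 methyl centre is erased in step 8, so its epimer is carried along.

**Step 7**
Reactants: 9 cis-fused silyl enol ether ketone, 10 1,1-dibromoethane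
Product: 13 cis-fused 3-(tert-butyldimethylsilyloxy)-8-(triisopropylsilyloxy)-6,7-(isopropylidenedioxy)-1,5,5,9-tetramethyl-4,4a,5,6,7,9a-hexahydro-1H-benzo[7]annulene (benzo[7]annulene numbering), via lithium dibromoethyl carbinolate 11 (not isolated), via ring-expanded lithium enolate 12 (not isolated)
Conditions: 10, LiTMP, THF, −95 °C; n-BuLi, −95 → −78 °C; TIPSOTf, −78 → 0 °C
Reagents that add atoms: triisopropylsilyl triflate, CC(C)[Si](OS(=O)(=O)C(F)(F)F)(C(C)C)C(C)C
Why: Nozaki–Yamamoto β-oxido carbenoid ring expansion (1,2-shift): CH3CBr2Li adds to the only free carbonyl, Br/Li exchange triggers migration of the ring-fusion carbon (with retention; the α-alkoxy carbon is a poor migrating group), and the regiodefined tetrasubstituted enolate is trapped as its TIPS ether.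

**Step 8**
Reactants: 13 bis(silyl enol ether)
Product: 14 cis-fused 8-(triisopropylsilyloxy)-6,7-(isopropylidenedioxy)-1,5,5,9-tetramethyl-4,4a,5,6,7,9a-hexahydro-3H-benzo[7]annulen-3-one
Conditions: Pd(OAc)2 (1.1 equiv), MeCN, 40 °C
Reagents that add atoms: none
Why: Saegusa–Ito oxidation occurs at the less hindered trisubstituted TBS enol ether (β-H elimination towards the methyl-bearing carbon), while the tetrasubstituted TIPS enol ether transmetalates far more slowly; the resulting enone makes C4 the only α′ position.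

**Step 9**
Reactants: 14 enone TIPS enol ether
Product: 16 4-(methanesulfonyloxy) derivative of 14 (OMs on C4 trans to the C4a–C5 bond), via potassium α′-alkoxide 15 (not isolated)
Conditions: KHMDS, THF, −78 °C; 2-(phenylsulfonyl)-3-phenyloxaziridine; then MsCl, −78 → 0 °C
Reagents that add atoms: 2-(phenylsulfonyl)-3-phenyloxaziridine, O1C(c2ccccc2)N1S(=O)(=O)c1ccccc1; methanesulfonyl chloride, CS(Cl)(=O)=O
Why: Davis hydroxylation of the kinetic cross-conjugated α′-enolate occurs anti to the adjacent CMe2-bearing ring-fusion substituent (2,3-trans rule), and the alkoxide is mesylated in situ before it can epimerise.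

**Step 10**
Reactants: 16 keto mesylate TIPS enol ether
Product: 19 7,8-O-isopropylidene-7,8-dihydroxylongipin-2-ene-1,9-dione, via C9/C10 enolate 17 (not isolated), via bridged C1 aldolate 18 (not isolated)
Conditions: TASF (1.2 equiv), THF, −40 °C → rt
Reagents that add atoms: none
Why: Proposed new method: fluoride unmasks the regiodefined C10 enolate, which adds across the ring to the C1 ketone (5-ring aldol) to give a 1-oxido-bicyclo[2.2.1] aldolate whose C1–C10 bond is antiperiplanar to the endo C11–OMs bond, so an alkoxide-driven semipinacol 1,2-shift moves C10 from C1 to C11 with inversion at C11, contracting the bicyclo[2.2.1] unit to the bicyclo[3.1.1] (cyclobutane) core and regenerating the C1 carbonyl; C10 is set by the ring constraint (C9 syn to C5), the strain increase is paid for by C=O formation and mesylate loss, and a direct 4-exo displacement would converge on the same product; the closest known reactions are the semipinacol rearrangement of β-sulfonyloxy alkoxides and the addition/1,2-shift substitution of α-halo ketones.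

**Step 11**
Reactants: 19 tricyclic enone ketone acetonide
Product: 21 7,8-dihydroxylongipinane-1,9-dione, via saturated acetonide 20 (not isolated)
Conditions: H2 (1 atm), 10% Pd/C, EtOAc, rt; filter; then AcOH/H2O (4:1), 40 °C
Reagents that add atoms: none
Why: Heterogeneous hydrogenation of the verbenone-type enone from the face flanked by C5–H, away from the C10 methyl (as in verbenone → cis-verbanone), sets C3; mild acid then hydrolyses the acetonide.

**Step 12**
Reactants: 21 diol dione, 22 3-methylbutanoyl chloride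
Product: 23 7-hydroxy-8-(3-methylbutanoyloxy)longipinane-1,9-dione
Conditions: 22 (1.1 equiv), pyridine, CH2Cl2, −20 °C
Reagents that add atoms: none
Why: Selective acylation of the less hindered α-ketol hydroxyl (C8) over the neopentyl C7 hydroxyl next to CMe2.

**Step 13**
Reactants: 23 mono-isovalerate
Product: 24 7,9-dihydroxy-8-(3-methylbutanoyloxy)longipinan-1-one
Conditions: Me4NBH(OAc)3, MeCN/AcOH (1:1), −30 °C
Reagents that add atoms: none
Why: Evans–Saksena hydroxyl-directed reduction: hydride is delivered intramolecularly from the C7–O–B face to the β-hydroxy ketone, giving the 1,3-anti diol (C9–OH trans to the C7 and C8 oxygens); the isolated C1 ketone has no directing hydroxyl and is not reduced.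

**Step 14**
Reactants: 24 diol mono-isovalerate, 25 angelic acid
Product: 26 9-angeloyloxy-7-hydroxy-8-(3-methylbutanoyloxy)longipinan-1-one (CNP0323312.1)
Conditions: 25, 2,4,6-trichlorobenzoyl chloride, Et3N, toluene, rt; then 24, toluene, 75 °C (no DMAP)
Reagents that add atoms: none
Why: Yamaguchi-type mixed-anhydride esterification without DMAP keeps the Z (angelate) geometry; C9–OH should react in preference to C7–OH, which is flanked by the gem-dimethyl carbon and the cis ester.

**Compound list**
1 | 2,2-dimethylpropane-1,3-diol | OCC(C)(C)CO | starting material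
2 | 2,2-dimethylpropanedial | O=CC(C)(C)C=O | intermediate
3 | hydroxyacetone | CC(=O)CO | starting material
4 | (3S,4S)-3,4-dihydroxy-2,2-dimethyl-5-oxohexanal | CC(=O)[C@@H](O)[C@@H](O)C(C)(C)C=O | intermediate
5 | 2-[(4S,5S)-5-acetyl-2,2-dimethyl-1,3-dioxolan-4-yl]-2-methylpropanal | CC(=O)[C@@H](OC(C)(C)O1)[C@@H]1C(C)(C)C=O | intermediate
6 | (3aS,7aS)-2,2,7,7-tetramethyl-7,7a-dihydro-1,3-benzodioxol-4(3aH)-one | O=C1[C@@H](OC(C)(C)O2)[C@@H]2C(C)(C)C=C1 | intermediate
7 | (E)-pent-3-en-2-one | C/C=C/C(C)=O | starting material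
8 | (E)-2-(tert-butyldimethylsilyloxy)penta-1,3-diene | C=C(O[Si](C)(C)C(C)(C)C)/C=C/C | intermediate
9 | cis-fused decalinone TBS enol ether acetonide | O=C1[C@@H](OC(C)(C)O2)[C@@H]2C(C)(C)[C@@H]3CC(O[Si](C)(C)C(C)(C)C)=C[C@H](C)[C@H]13 | intermediate
10 | 1,1-dibromoethane | CC(Br)Br | starting material
11 | lithium dibromoethyl carbinolate (carbinol carbon undefined) | CC(Br)(Br)C1([O-])[C@@H](OC(C)(C)O2)[C@@H]2C(C)(C)[C@@H]3CC(O[Si](C)(C)C(C)(C)C)=C[C@H](C)[C@H]13.[Li+] | intermediate
12 | ring-expanded lithium enolate | CC1=C([O-])[C@@H](OC(C)(C)O2)[C@@H]2C(C)(C)[C@@H]3CC(O[Si](C)(C)C(C)(C)C)=C[C@H](C)[C@H]13.[Li+] | intermediate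
13 | cis-fused 6/7 bis(silyl enol ether) | CC1=C(O[Si](C(C)C)(C(C)C)C(C)C)[C@@H](OC(C)(C)O2)[C@@H]2C(C)(C)[C@@H]3CC(O[Si](C)(C)C(C)(C)C)=C[C@H](C)[C@H]13 | intermediate
14 | cis-fused 6/7 enone TIPS enol ether | CC1=C(O[Si](C(C)C)(C(C)C)C(C)C)[C@@H](OC(C)(C)O2)[C@@H]2C(C)(C)[C@@H]3CC(=O)C=C(C)[C@H]13 | intermediate
15 | potassium α′-alkoxide of 14 | CC1=C(O[Si](C(C)C)(C(C)C)C(C)C)[C@@H](OC(C)(C)O2)[C@@H]2C(C)(C)[C@@H]3[C@@H]([O-])C(=O)C=C(C)[C@H]13.[K+] | intermediate
16 | α′-mesyloxy enone TIPS enol ether | CC1=C(O[Si](C(C)C)(C(C)C)C(C)C)[C@@H](OC(C)(C)O2)[C@@H]2C(C)(C)[C@@H]3[C@@H](OS(C)(=O)=O)C(=O)C=C(C)[C@H]13 | intermediate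
17 | C9/C10 enolate (TAS salt) | CC1=C([O-])[C@@H](OC(C)(C)O2)[C@@H]2C(C)(C)[C@@H]3[C@@H](OS(C)(=O)=O)C(=O)C=C(C)[C@H]13.CN(C)[S+](N(C)C)N(C)C | intermediate
18 | bridged bicyclo[2.2.1] C1 aldolate (TAS salt) | C[C@]12C(=O)[C@@H](OC(C)(C)O3)[C@@H]3C(C)(C)[C@@H]4[C@@H](OS(C)(=O)=O)[C@@]1([O-])C=C(C)[C@H]24.CN(C)[S+](N(C)C)N(C)C | intermediate
19 | 7,8-O-isopropylidene-7,8-dihydroxylongipin-2-ene-1,9-dione | O=C1[C@@H](OC(C)(C)O4)[C@@H]4C(C)(C)[C@H]2[C@@H]3C(C)=CC(=O)[C@H]2[C@@]31C | intermediate
20 | 7,8-O-isopropylidene-7,8-dihydroxylongipinane-1,9-dione | O=C1[C@@H](OC(C)(C)O4)[C@@H]4C(C)(C)[C@H]2[C@@H]3[C@@H](C)CC(=O)[C@H]2[C@@]31C | intermediate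
21 | 7,8-dihydroxylongipinane-1,9-dione | O=C1[C@@H](O)[C@@H](O)C(C)(C)[C@H]2[C@@H]3[C@@H](C)CC(=O)[C@H]2[C@@]31C | intermediate
22 | 3-methylbutanoyl chloride | CC(C)CC(Cl)=O | starting material
23 | 7-hydroxy-8-(3-methylbutanoyloxy)longipinane-1,9-dione | O=C1[C@@H](OC(=O)CC(C)C)[C@@H](O)C(C)(C)[C@H]2[C@@H]3[C@@H](C)CC(=O)[C@H]2[C@@]31C | intermediate
24 | 7,9-dihydroxy-8-(3-methylbutanoyloxy)longipinan-1-one | O[C@@H]1[C@@H](OC(=O)CC(C)C)[C@@H](O)C(C)(C)[C@H]2[C@@H]3[C@@H](C)CC(=O)[C@H]2[C@@]31C | intermediate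
25 | angelic acid ((Z)-2-methylbut-2-enoic acid) | C/C=C(/C)C(=O)O | starting material
26 | CNP0323312.1 | C/C=C(/C)C(=O)O[C@@H]1[C@@H](OC(=O)CC(C)C)[C@@H](O)C(C)(C)[C@H]2[C@@H]3[C@@H](C)CC(=O)[C@H]2[C@@]31C | target

**Step count**
Total steps: 14. Longest linear sequence: 13 (steps 1–4 and 6–14; step 5 is a side branch).

**Steps most likely to fail, with fallbacks**

Step 10 (the proposed new cascade) may stall at O-alkylation, or at enolisation and epimerisation of C11. The fallback uses known oxidative enol-silane coupling and sets out from 14. LDA/TMSCl at −78 °C gives the cross-conjugated bis(silyl enol ether) F1. Ceric ammonium nitrate with NaHCO3 in MeCN at −30 °C then joins the two enol-silane carbons (C10–C11) directly, with no mesylate and no 1,2-shift. It comes back to the route at 19.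

Step 7 (carbenoid ring expansion) may fail through enolisation of the hindered ketone or poor addition of the bulky carbenoid. The fallback sets out from 9 and uses the non-basic Lewis-acid-catalysed diazoalkane homologation. Diazoethane with Sc(OTf)3 (cat.) in toluene at −78 °C inserts CH(CH3) on the ring-fusion side, because the α-alkoxy carbon migrates poorly, giving the ring-expanded α-methyl ketone F2 as a mixture of methine epimers. Thermodynamic silylation (TIPSOTf, Et3N, CH2Cl2) to the tetrasubstituted enol ether comes back to the route at 13.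

Step 14 (angeloylation of C9–OH in the presence of free C7–OH) may lack selectivity, because both hydroxyls sit next to a quaternary carbon. The fallback sets out from 21 and uses a protecting-group detour. Me4NBH(OAc)3 reduces the C9 ketone first to the 7,8,9-triol F3. 2-Methoxypropene/PPTS ties the cis-7,8-diol up as the 7,8-acetonide F4, leaving C9–OH as the only hydroxyl. The same mixed-anhydride angeloylation gives the angelate acetonide F5. Aqueous AcOH gives the 9-angelate 7,8-diol F6. Isovaleryl chloride/pyridine at −20 °C then acylates the less hindered C8–OH, and the sequence comes back to the route at 26.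

**Further compounds**
F1 | step 10 | cis-fused 6/7 cross-conjugated TMS dienol ether / TIPS enol ether | CC1=C(O[Si](C(C)C)(C(C)C)C(C)C)[C@@H](OC(C)(C)O2)[C@@H]2C(C)(C)[C@@H]3C=C(O[Si](C)(C)C)C=C(C)[C@H]13
F2 | step 7 | ring-expanded α-methyl cycloheptanone TBS enol ether (methine epimers) | CC1C(=O)[C@@H](OC(C)(C)O2)[C@@H]2C(C)(C)[C@@H]3CC(O[Si](C)(C)C(C)(C)C)=C[C@H](C)[C@H]13
F3 | step 14 | 7,8,9-trihydroxylongipinan-1-one | O[C@@H]1[C@@H](O)[C@@H](O)C(C)(C)[C@H]2[C@@H]3[C@@H](C)CC(=O)[C@H]2[C@@]31C
F4 | step 14 | 9-hydroxy-7,8-O-isopropylidene-7,8-dihydroxylongipinan-1-one | O[C@@H]1[C@@H](OC(C)(C)O4)[C@@H]4C(C)(C)[C@H]2[C@@H]3[C@@H](C)CC(=O)[C@H]2[C@@]31C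
F5 | step 14 | 9-angeloyloxy-7,8-O-isopropylidene-7,8-dihydroxylongipinan-1-one | C/C=C(/C)C(=O)O[C@@H]1[C@@H](OC(C)(C)O4)[C@@H]4C(C)(C)[C@H]2[C@@H]3[C@@H](C)CC(=O)[C@H]2[C@@]31C
F6 | step 14 | 9-angeloyloxy-7,8-dihydroxylongipinan-1-one | C/C=C(/C)C(=O)O[C@@H]1[C@@H](O)[C@@H](O)C(C)(C)[C@H]2[C@@H]3[C@@H](C)CC(=O)[C@H]2[C@@]31C
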